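**Plan**
- Retrosynthesis: the target is cut at C11=C12 and C11′=C12′ (two Wittig olefinations on the central C10 dialdehyde). Each C20 half is then cut at C11–P/C9=C10 (vinyl carbinol to allyl phosphonium salt), at C6–C7 (acetylide addition to a ring enone), at the side-chain C=C on C2 (Wittig), and last at C2–vinyl and C1–CH3.
- Enabling feature: in ring A (prenyl ring) and ring B (hydroxyprenyl ring) the tertiary stereocentre C2 has the same local sense and lies next to the quaternary gem-dimethyl carbon C1. These two carbons are the β- and α-carbons of 2-methylcyclohex-2-enone, so one vinyl ketone serves both rings.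
- Forward: no ring is closed, the enone ring is carried through. Conjugate vinylation/methylation (C2, C1), C5 methylation and dehydrogenation, then acetylide addition at C6 and oxidative 1,3-transposition give one C4-oxo enone. Both halves branch from it; the ring A half is joined to the dialdehyde first, the ring B half last.
- Stereochemistry: C2 and C2′ come from the chiral copper catalyst. C6 (2,6-cis, ring A) and C6′ (2,6-trans, ring B) come from antipodal oxazaborolidine reductions of the common enone at C4, each relayed to C6 by a stereospecific allylic-diazene reductive transposition that also places the ring double bond at C4=C5.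
- Alkene geometry: C7=C8 by trans-hydroalumination, the hydroxyprenyl C=C by an E-selective stabilised Wittig, C9=C10 and C11=C12 by thermodynamic equilibration.

Key step: step 1

Remark: the SMILES defines ring A as 2S,6R (side chains cis) and ring B as 2′R,6′S (side chains trans), so C6 is set by reagent control rather than by base-mediated deconjugation of a conjugated ring ester, which would also favour the exocyclic alkene; the silyloxy carbon of the five-carbon alkynyl arm (later C9) is racemic and is carried as an inconsequential epimer mixture until it becomes sp2; TBSO = tert-butyldimethylsilyloxy.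

**Route**

Step 1
Reactants: 1 2-methylcyclohex-2-en-1-one; 2 vinylmagnesium bromide; 3 iodomethane
Product: 5 (R)-2,2-dimethyl-3-vinylcyclohexan-1-one, via bromomagnesium enolate 4 (not isolated)
Conditions: CuBr·SMe2 (5 mol %), (R)-1-[(S)-2-(diphenylphosphino)ferrocenyl]ethyldicyclohexylphosphine (6 mol %), t-BuOMe, −78 °C, slow addition of 2 (1.2 equiv); then 3 (5 equiv), DMPU, −78 → 0 °C
Reagents that add atoms: vinylmagnesium bromide, C=C[Mg]Br; iodomethane, CI
Why: Transmetallation of the Grignard reagent onto the chiral monovalent copper bromide–diphosphine complex gives a vinylcopper species that π-complexes the enone; oxidative addition at C3 to a trivalent copper σ-alkyl intermediate and reductive elimination form the C3–vinyl bond and leave the tetrasubstituted bromomagnesium enolate 4 with the enolate carbon fixed at C2. The closest known reaction type is the copper-catalysed asymmetric conjugate addition of Grignard reagents to α-substituted cyclic enones with alkylation of the enolate in the same flask; no ring is closed. The one new stereocentre, C3 of 5 (C2 and C2′ of the target), is controlled by enantioface discrimination through the ferrocenyl diphosphine on copper, and the ligand antipode that gives the (R)-ketone is used (the mirror-image ligand if a first run shows the opposite sense). The second bond, C2–CH3, forms by SN2 attack of the enolate carbon on iodomethane and makes a gem-dimethyl carbon, so no diastereoselectivity is needed. The step needs 1,4- over 1,2-addition (copper catalysis, low temperature, slow addition), regiospecific alkylation (the magnesium enolate does not equilibrate and only the methyl-bearing carbon is nucleophilic) and C- over O-methylation (dipolar cosolvent with a soft electrophile).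

Step 2
Reactants: 5 (R)-2,2-dimethyl-3-vinylcyclohexan-1-one
Product: 7 (R)-3-(2-hydroxyethyl)-2,2-dimethylcyclohexan-1-one, via catechol boronate 6 (not isolated)
Conditions: catecholborane (1.3 equiv), RhCl(PPh3)3 (2 mol %), THF, 0 → 23 °C; then NaOH, H2O2, EtOH/H2O, 0 °C
Reagents that add atoms: hydrogen peroxide, OO
Why: Rhodium-catalysed hydroboration of the terminal alkene is much faster than uncatalysed reduction of the hindered ketone by catecholborane, boron goes to the terminal carbon, and alkaline peroxide oxidation (hydroboration–oxidation) gives the primary alcohol without touching C3.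

Step 3
Reactants: 7 (R)-3-(2-hydroxyethyl)-2,2-dimethylcyclohexan-1-one
Product: 8 (R)-3-[2-(TBSO)ethyl]-2,2-dimethylcyclohexan-1-one
Conditions: t-BuMe2SiCl (1.2 equiv), imidazole, DMF, 23 °C
Reagents that add atoms: tert-butyldimethylsilyl chloride, CC(C)(C)[Si](C)(C)Cl
Why: Imidazole-promoted silyl ether formation masks the primary alcohol for the enolate, organolithium and chromium steps; no stereocentre is affected.

Step 4
Reactants: 8 (R)-3-[2-(TBSO)ethyl]-2,2-dimethylcyclohexan-1-one; 3 iodomethane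
Product: 10 (3R)-3-[2-(TBSO)ethyl]-2,2,6-trimethylcyclohexan-1-one, via lithium enolate 9 (not isolated)
Conditions: LiN(iPr)2 (1.1 equiv), THF, −78 °C; then 3 (3 equiv), −78 → 0 °C
Reagents that add atoms: iodomethane, CI
Why: Kinetic enolate alkylation: the α′-methylene is the only enolisable position, so one enolate forms and SN2 methylation installs the future C5 methyl; the new stereocentre forms unselectively and is erased in step 5.

Step 5
Reactants: 10 (3R)-3-[2-(TBSO)ethyl]-2,2,6-trimethylcyclohexan-1-one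
Product: 12 (5R)-5-[2-(TBSO)ethyl]-2,6,6-trimethylcyclohex-2-en-1-one, via trimethylsilyl enol ether 11 (not isolated)
Conditions: Me3SiOTf (1.5 equiv), Et3N (3 equiv), CH2Cl2, 0 → 23 °C; solvent exchange; Pd(OAc)2 (1.1 equiv), MeCN, 23 °C
Reagents that add atoms: none
Why: Saegusa–Ito dehydrogenation: the only possible silyl enol ether is palladated by divalent palladium and β-hydride elimination towards the ring methylene should give the endocyclic enone, which removes the stereocentre made in step 4.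

Step 6
Reactants: 13 3-methylpent-1-en-4-yn-3-ol
Product: 14 tert-butyldimethyl[(3-methylpent-1-en-4-yn-3-yl)oxy]silane
Conditions: t-BuMe2SiOTf (1.2 equiv), 2,6-lutidine, CH2Cl2, 0 → 23 °C
Reagents that add atoms: tert-butyldimethylsilyl trifluoromethanesulfonate, CC(C)(C)[Si](C)(C)OS(=O)(=O)C(F)(F)F
Why: Silyl ether formation at the tertiary propargylic alcohol with a silyl triflate and a hindered base protects the carbinol from the later chromium oxidant; the centre is racemic.

Step 7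
Reactants: 12 (5R)-5-[2-(TBSO)ethyl]-2,6,6-trimethylcyclohex-2-en-1-one; 14 tert-butyldimethyl[(3-methylpent-1-en-4-yn-3-yl)oxy]silane
Product: 16 (5R)-5-[2-(TBSO)ethyl]-1-[3-(TBSO)-3-methylpent-4-en-1-yn-1-yl]-2,6,6-trimethylcyclohex-2-en-1-ol, via lithium acetylide 15 (not isolated)
Conditions: 14 (1.3 equiv), n-BuLi (1.25 equiv), THF, −78 °C; then 12, −78 → 0 °C; H2O
Reagents that add atoms: none
Why: 1,2-Addition of a lithium acetylide, a small hard nucleophile that does not add 1,4, to the hindered enone carbonyl forms the C6–C7 bond; the new carbinol centre becomes sp2 in step 8, so its configuration does not matter.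

Step 8
Reactants: 16 (5R)-5-[2-(TBSO)ethyl]-1-[3-(TBSO)-3-methylpent-4-en-1-yn-1-yl]-2,6,6-trimethylcyclohex-2-en-1-ol
Product: 17 (5S)-5-[2-(TBSO)ethyl]-3-[3-(TBSO)-3-methylpent-4-en-1-yn-1-yl]-2,4,4-trimethylcyclohex-2-en-1-one
Conditions: [C5H5NH][CrO3Cl] (3 equiv), NaOAc, 4 Å molecular sieves, CH2Cl2, 23 °C
Reagents that add atoms: pyridinium chlorochromate, [O-][Cr](=O)(=O)Cl.c1cc[nH+]cc1
Why: Babler–Dauben oxidative transposition: the chromate ester of the tertiary allylic alcohol undergoes a [3,3] shift to the ring CH and is oxidised to the enone, which moves oxygen from C6 to C4 and makes C5=C6; the alkynyl arm cannot take part and the tertiary silyl ether is inert.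

Step 9
Reactants: 17 (5S)-5-[2-(TBSO)ethyl]-3-[3-(TBSO)-3-methylpent-4-en-1-yn-1-yl]-2,4,4-trimethylcyclohex-2-en-1-one
Product: 18 (1R,5S)-5-[2-(TBSO)ethyl]-3-[3-(TBSO)-3-methylpent-4-en-1-yn-1-yl]-2,4,4-trimethylcyclohex-2-en-1-ol
Conditions: (S)-1-methyl-3,3-diphenyltetrahydro-1H,3H-pyrrolo[1,2-c][1,3,2]oxazaborole (0.3 equiv), catecholborane (1.8 equiv), toluene, −78 °C; then MeOH, aq. NaOH
Reagents that add atoms: none
Why: Corey–Bakshi–Shibata reduction: the oxazaborolidine binds the carbonyl with the α-methylated alkenyl flank as the large group and the ring CH2 as the small one, so the (S)-catalyst should give the (1R)-carbinol under reagent control (OH cis to the C5 side chain), 1,2-selectively and without hydroborating the vinyl or alkynyl groups at −78 °C.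

Step 10
Reactants: 18 (1R,5S)-5-[2-(TBSO)ethyl]-3-[3-(TBSO)-3-methylpent-4-en-1-yn-1-yl]-2,4,4-trimethylcyclohex-2-en-1-ol
Product: 21 tert-butyl(2-{(1R,5R)-5-[3-(TBSO)-3-methylpent-4-en-1-yn-1-yl]-4,6,6-trimethylcyclohex-3-en-1-yl}ethoxy)dimethylsilane, via sulfonylhydrazine 19 (not isolated), via allylic diazene 20 (not isolated)
Conditions: 2-nitrobenzenesulfonylhydrazide (3 equiv), PPh3 (3 equiv), diethyl azodicarboxylate (3 equiv), THF, −30 °C; then 23 °C
Reagents that add atoms: none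
Why: Reductive 1,3-transposition of an allylic alcohol through an allylic diazene: Mitsunobu displacement inverts the carbinol carbon, loss of 2-nitrobenzenesulfinic acid gives the monoalkyl diazene, and its retro-ene loss of N2 delivers hydrogen suprafacially to the alkyne-bearing carbon, so the new stereocentre (C6 of the target, R) has H anti to the original hydroxyl, the side chains are 2,6-cis and the double bond sits at C4=C5.

Step 11
Reactants: 21 tert-butyl(2-{(1R,5R)-5-[3-(TBSO)-3-methylpent-4-en-1-yn-1-yl]-4,6,6-trimethylcyclohex-3-en-1-yl}ethoxy)dimethylsilane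
Product: 22 2-[(1R,5R)-5-(3-hydroxy-3-methylpent-4-en-1-yn-1-yl)-4,6,6-trimethylcyclohex-3-en-1-yl]ethan-1-ol
Conditions: Bu4NF (4 equiv), THF, 23 → 45 °C
Reagents that add atoms: none
Why: Fluoride-mediated desilylation cleaves both silyl ethers (the tertiary one needs mild warming), and the propargylic C6–H is not acidic enough to be affected.

Step 12
Reactants: 22 2-[(1R,5R)-5-(3-hydroxy-3-methylpent-4-en-1-yn-1-yl)-4,6,6-trimethylcyclohex-3-en-1-yl]ethan-1-ol
Product: 23 2-[(1R,5R)-5-(3-hydroxy-3-methylpent-4-en-1-yn-1-yl)-4,6,6-trimethylcyclohex-3-en-1-yl]acetaldehyde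
Conditions: Dess–Martin periodinane (1.3 equiv), NaHCO3, CH2Cl2, 0 → 23 °C
Reagents that add atoms: none
Why: Dess–Martin oxidation converts the primary alcohol into the aldehyde under buffered, non-epimerising conditions; the tertiary alcohol cannot be oxidised.

Step 13
Reactants: 23 2-[(1R,5R)-5-(3-hydroxy-3-methylpent-4-en-1-yn-1-yl)-4,6,6-trimethylcyclohex-3-en-1-yl]acetaldehyde
Product: 24 3-methyl-5-[(1R,5S)-2,6,6-trimethyl-5-(3-methylbut-2-en-1-yl)cyclohex-2-en-1-yl]pent-1-en-4-yn-3-ol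
Conditions: isopropyltriphenylphosphonium iodide (1.5 equiv), NaN(SiMe3)2 (1.4 equiv), THF, 0 °C; then 23, −78 → 23 °C
Reagents that add atoms: isopropyltriphenylphosphonium iodide, CC(C)[P+](c1ccccc1)(c1ccccc1)c1ccccc1.[I-]
Why: Wittig olefination with the non-stabilised isopropylidene ylide turns the aldehyde into the prenyl alkene, which has no geometry to control; the free tertiary alcohol is tolerated.

Step 14
Reactants: 24 3-methyl-5-[(1R,5S)-2,6,6-trimethyl-5-(3-methylbut-2-en-1-yl)cyclohex-2-en-1-yl]pent-1-en-4-yn-3-ol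
Product: 25 (1E)-3-methyl-1-[(1R,5S)-2,6,6-trimethyl-5-(3-methylbut-2-en-1-yl)cyclohex-2-en-1-yl]penta-1,4-dien-3-ol
Conditions: LiAlH4 (3 equiv), THF, 0 → 66 °C; H2O, aq. NaOH
Reagents that add atoms: none
Why: Hydroxyl-directed trans-hydroalumination of the propargylic alcohol (propargylic to E-allylic alcohol reduction) should give the E C7=C8 alkene; isolated alkenes and the C6 stereocentre are untouched.

Step 15
Reactants: 25 (1E)-3-methyl-1-[(1R,5S)-2,6,6-trimethyl-5-(3-methylbut-2-en-1-yl)cyclohex-2-en-1-yl]penta-1,4-dien-3-ol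
Product: 26 {(2E,4E)-3-methyl-5-[(1R,5S)-2,6,6-trimethyl-5-(3-methylbut-2-en-1-yl)cyclohex-2-en-1-yl]penta-2,4-dien-1-yl}triphenylphosphonium bromide
Conditions: PPh3·HBr (1.05 equiv), MeOH, 0 → 23 °C
Reagents that add atoms: triphenylphosphine hydrobromide, [Br-].[PH+](c1ccccc1)(c1ccccc1)c1ccccc1
Why: Ionisation of the tertiary bis-allylic alcohol gives a pentadienyl cation that triphenylphosphine captures at the terminal carbon (SN1′ phosphonium salt formation); the new C9=C10 bond should be E by thermodynamic preference and C6 is not touched.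

Step 16
Reactants: 26 {(2E,4E)-3-methyl-5-[(1R,5S)-2,6,6-trimethyl-5-(3-methylbut-2-en-1-yl)cyclohex-2-en-1-yl]penta-2,4-dien-1-yl}triphenylphosphonium bromide; 27 (2E,4E,6E)-2,7-dimethylocta-2,4,6-trienedial
Product: 28 (2E,4E,6E,8E,10E,12E)-2,7,11-trimethyl-13-[(1R,5S)-2,6,6-trimethyl-5-(3-methylbut-2-en-1-yl)cyclohex-2-en-1-yl]trideca-2,4,6,8,10,12-hexaenal
Conditions: 27 (3 equiv), NaOMe (1.1 equiv), CH2Cl2/MeOH, 0 → 23 °C; then heptane, 80 °C
Reagents that add atoms: none
Why: Wittig olefination of the semistabilised allylic ylide, made in situ, with an excess of the symmetrical dialdehyde should give the mono-olefinated C30 aldehyde, and heating equilibrates the new C11=C12 bond to E.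

Step 17
Reactants: 17 (5S)-5-[2-(TBSO)ethyl]-3-[3-(TBSO)-3-methylpent-4-en-1-yn-1-yl]-2,4,4-trimethylcyclohex-2-en-1-one
Product: 29 (1S,5S)-5-[2-(TBSO)ethyl]-3-[3-(TBSO)-3-methylpent-4-en-1-yn-1-yl]-2,4,4-trimethylcyclohex-2-en-1-ol
Conditions: (R)-1-methyl-3,3-diphenyltetrahydro-1H,3H-pyrrolo[1,2-c][1,3,2]oxazaborole (0.3 equiv), catecholborane (1.8 equiv), toluene, −78 °C; then MeOH, aq. NaOH
Reagents that add atoms: none
Why: Corey–Bakshi–Shibata reduction with the antipodal catalyst: the same model should now give the (1S)-carbinol (OH trans to the C5 side chain), reagent control overriding the remote ring stereocentre.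

Step 18
Reactants: 29 (1S,5S)-5-[2-(TBSO)ethyl]-3-[3-(TBSO)-3-methylpent-4-en-1-yn-1-yl]-2,4,4-trimethylcyclohex-2-en-1-ol
Product: 32 tert-butyl(2-{(1R,5S)-5-[3-(TBSO)-3-methylpent-4-en-1-yn-1-yl]-4,6,6-trimethylcyclohex-3-en-1-yl}ethoxy)dimethylsilane, via sulfonylhydrazine 30 (not isolated), via allylic diazene 31 (not isolated)
Conditions: 2-nitrobenzenesulfonylhydrazide (3 equiv), PPh3 (3 equiv), diethyl azodicarboxylate (3 equiv), THF, −30 °C; then 23 °C
Reagents that add atoms: none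
Why: Reductive 1,3-transposition through the allylic diazene as in step 10: Mitsunobu inversion followed by suprafacial retro-ene hydrogen delivery puts H anti to the original hydroxyl, which here sets C6′ (S) with the side chains 2,6-trans.

Step 19
Reactants: 32 tert-butyl(2-{(1R,5S)-5-[3-(TBSO)-3-methylpent-4-en-1-yn-1-yl]-4,6,6-trimethylcyclohex-3-en-1-yl}ethoxy)dimethylsilane
Product: 33 2-[(1R,5S)-5-(3-hydroxy-3-methylpent-4-en-1-yn-1-yl)-4,6,6-trimethylcyclohex-3-en-1-yl]ethan-1-ol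
Conditions: Bu4NF (4 equiv), THF, 23 → 45 °C
Reagents that add atoms: none
Why: Fluoride-mediated desilylation of both silyl ethers, as in step 11, leaves the stereocentres untouched.

Step 20
Reactants: 33 2-[(1R,5S)-5-(3-hydroxy-3-methylpent-4-en-1-yn-1-yl)-4,6,6-trimethylcyclohex-3-en-1-yl]ethan-1-ol
Product: 34 2-[(1R,5S)-5-(3-hydroxy-3-methylpent-4-en-1-yn-1-yl)-4,6,6-trimethylcyclohex-3-en-1-yl]acetaldehyde
Conditions: Dess–Martin periodinane (1.3 equiv), NaHCO3, CH2Cl2, 0 → 23 °C
Reagents that add atoms: none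
Why: Dess–Martin oxidation of the primary alcohol to the aldehyde, as in step 12; the tertiary alcohol is inert.

Step 21
Reactants: 34 2-[(1R,5S)-5-(3-hydroxy-3-methylpent-4-en-1-yn-1-yl)-4,6,6-trimethylcyclohex-3-en-1-yl]acetaldehyde
Product: 35 ethyl (2E)-4-[(1R,5S)-5-(3-hydroxy-3-methylpent-4-en-1-yn-1-yl)-4,6,6-trimethylcyclohex-3-en-1-yl]-2-methylbut-2-enoate
Conditions: ethyl 2-(triphenylphosphoranylidene)propanoate (1.5 equiv), CH2Cl2, 23 → 40 °C
Reagents that add atoms: ethyl 2-(triphenylphosphoranylidene)propanoate, CCOC(=O)C(C)=P(c1ccccc1)(c1ccccc1)c1ccccc1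
Why: Wittig olefination with the stabilised α-methyl ylide should give the trisubstituted enoate with E geometry, which fixes the side-chain double bond of ring B.

Step 22
Reactants: 35 ethyl (2E)-4-[(1R,5S)-5-(3-hydroxy-3-methylpent-4-en-1-yn-1-yl)-4,6,6-trimethylcyclohex-3-en-1-yl]-2-methylbut-2-enoate
Product: 36 (2E)-4-{(1R,5S)-5-[(1E)-3-hydroxy-3-methylpenta-1,4-dien-1-yl]-4,6,6-trimethylcyclohex-3-en-1-yl}-2-methylbut-2-en-1-ol
Conditions: LiAlH4 (4 equiv), THF, 0 → 66 °C; H2O, aq. NaOH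
Reagents that add atoms: none
Why: LiAlH4 effects two known reductions in one operation, 1,2-reduction of the α,β-unsaturated ester to the E-allylic alcohol and hydroxyl-directed trans-hydroalumination of the propargylic alcohol to the E C7′=C8′ alkene.

Step 23
Reactants: 36 (2E)-4-{(1R,5S)-5-[(1E)-3-hydroxy-3-methylpenta-1,4-dien-1-yl]-4,6,6-trimethylcyclohex-3-en-1-yl}-2-methylbut-2-en-1-ol
Product: 37 (2E)-4-{(1R,5S)-5-[(1E)-3-hydroxy-3-methylpenta-1,4-dien-1-yl]-4,6,6-trimethylcyclohex-3-en-1-yl}-2-methylbut-2-en-1-yl acetate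
Conditions: Ac2O (1.1 equiv), pyridine, CH2Cl2, 0 °C
Reagents that add atoms: acetic anhydride, CC(=O)OC(C)=O
Why: Selective acetylation of the primary allylic alcohol (the tertiary alcohol does not react under these conditions) keeps it from ionising or being captured by phosphine in step 24.

Step 24
Reactants: 37 (2E)-4-{(1R,5S)-5-[(1E)-3-hydroxy-3-methylpenta-1,4-dien-1-yl]-4,6,6-trimethylcyclohex-3-en-1-yl}-2-methylbut-2-en-1-yl acetate
Product: 38 {(2E,4E)-5-[(1S,5R)-5-[(2E)-4-acetoxy-3-methylbut-2-en-1-yl]-2,6,6-trimethylcyclohex-2-en-1-yl]-3-methylpenta-2,4-dien-1-yl}triphenylphosphonium bromide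
Conditions: PPh3·HBr (1.05 equiv), MeOH, 0 → 23 °C
Reagents that add atoms: triphenylphosphine hydrobromide, [Br-].[PH+](c1ccccc1)(c1ccccc1)c1ccccc1
Why: SN1′ phosphonium salt formation through the pentadienyl cation as in step 15; the primary allylic acetate should not ionise under these mild conditions.

Step 25
Reactants: 28 (2E,4E,6E,8E,10E,12E)-2,7,11-trimethyl-13-[(1R,5S)-2,6,6-trimethyl-5-(3-methylbut-2-en-1-yl)cyclohex-2-en-1-yl]trideca-2,4,6,8,10,12-hexaenal; 38 {(2E,4E)-5-[(1S,5R)-5-[(2E)-4-acetoxy-3-methylbut-2-en-1-yl]-2,6,6-trimethylcyclohex-2-en-1-yl]-3-methylpenta-2,4-dien-1-yl}triphenylphosphonium bromide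
Product: 40 (all-E)-(2S,6R,2′R,6′S)-2-(3-methylbut-2-en-1-yl)-2′-[(2E)-4-hydroxy-3-methylbut-2-en-1-yl]-ε,ε-carotene (target CNP0304855.1), via carotenoid acetate 39 (not isolated)
Conditions: 38 (1.3 equiv), NaOMe (3 equiv), CH2Cl2/MeOH, 0 → 23 °C; then heptane, 90 °C
Reagents that add atoms: none
Why: Wittig olefination of the in situ ylide with the C30 aldehyde forms C11′=C12′ and completes the C50 chain, excess NaOMe in MeOH removes the acetate by transesterification, and heating equilibrates the polyene to all-E; the C6–H bonds are not acidified by the ylide, so the four ring stereocentres are retained.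

**Compound list**

1 | 2-methylcyclohex-2-en-1-one | CC1=CCCCC1=O | starting material
2 | vinylmagnesium bromide | C=C[Mg]Br | starting material
3 | iodomethane | CI | starting material
4 | bromomagnesium (3R)-2-methyl-3-vinylcyclohex-1-en-1-olate | C=C[C@H]1CCCC(O[Mg]Br)=C1C | intermediate
5 | (R)-2,2-dimethyl-3-vinylcyclohexan-1-one | C=C[C@H]1CCCC(=O)C1(C)C | intermediate
6 | (S)-3-[2-(1,3,2-benzodioxaborol-2-yl)ethyl]-2,2-dimethylcyclohexan-1-one | C(C[C@H]1CCCC(=O)C1(C)C)B1Oc2ccccc2O1 | intermediate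
7 | (R)-3-(2-hydroxyethyl)-2,2-dimethylcyclohexan-1-one | OCC[C@H]1CCCC(=O)C1(C)C | intermediate
8 | (R)-3-[2-(TBSO)ethyl]-2,2-dimethylcyclohexan-1-one | CC(C)(C)[Si](C)(C)OCC[C@H]1CCCC(=O)C1(C)C | intermediate
9 | lithium (5R)-5-[2-(TBSO)ethyl]-6,6-dimethylcyclohex-1-en-1-olate | CC(C)(C)[Si](C)(C)OCC[C@H]1CCC=C(O[Li])C1(C)C | intermediate
10 | (3R)-3-[2-(TBSO)ethyl]-2,2,6-trimethylcyclohexan-1-one (C6 epimers) | CC(C)(C)[Si](C)(C)OCC[C@H]1CCC(C)C(=O)C1(C)C | intermediate
11 | tert-butyldimethyl{2-[(1R)-2,2,4-trimethyl-3-(trimethylsilyloxy)cyclohex-3-en-1-yl]ethoxy}silane | CC(C)(C)[Si](C)(C)OCC[C@H]1CCC(C)=C(O[Si](C)(C)C)C1(C)C | intermediate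
12 | (5R)-5-[2-(TBSO)ethyl]-2,6,6-trimethylcyclohex-2-en-1-one | CC(C)(C)[Si](C)(C)OCC[C@H]1CC=C(C)C(=O)C1(C)C | intermediate
13 | 3-methylpent-1-en-4-yn-3-ol (racemic) | C=CC(C)(O)C#C | starting material
14 | tert-butyldimethyl[(3-methylpent-1-en-4-yn-3-yl)oxy]silane (racemic) | C=CC(C)(O[Si](C)(C)C(C)(C)C)C#C | intermediate
15 | [3-(TBSO)-3-methylpent-4-en-1-yn-1-yl]lithium | [Li]C#CC(C)(O[Si](C)(C)C(C)(C)C)C=C | intermediate
16 | (5R)-5-[2-(TBSO)ethyl]-1-[3-(TBSO)-3-methylpent-4-en-1-yn-1-yl]-2,6,6-trimethylcyclohex-2-en-1-ol (carbinol centres unassigned) | CC(C)(C)[Si](C)(C)OCC[C@H]1CC=C(C)C(O)(C#CC(C)(O[Si](C)(C)C(C)(C)C)C=C)C1(C)C | intermediate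
17 | (5S)-5-[2-(TBSO)ethyl]-3-[3-(TBSO)-3-methylpent-4-en-1-yn-1-yl]-2,4,4-trimethylcyclohex-2-en-1-one | CC(C)(C)[Si](C)(C)OCC[C@H]1CC(=O)C(C)=C(C#CC(C)(O[Si](C)(C)C(C)(C)C)C=C)C1(C)C | intermediate
18 | (1R,5S)-5-[2-(TBSO)ethyl]-3-[3-(TBSO)-3-methylpent-4-en-1-yn-1-yl]-2,4,4-trimethylcyclohex-2-en-1-ol | CC(C)(C)[Si](C)(C)OCC[C@H]1C[C@@H](O)C(C)=C(C#CC(C)(O[Si](C)(C)C(C)(C)C)C=C)C1(C)C | intermediate
19 | N-{(1S,5R)-5-[2-(TBSO)ethyl]-3-[3-(TBSO)-3-methylpent-4-en-1-yn-1-yl]-2,4,4-trimethylcyclohex-2-en-1-yl}-2-nitrobenzenesulfonohydrazide | CC(C)(C)[Si](C)(C)OCC[C@H]1C[C@H](N(N)S(=O)(=O)c2ccccc2[N+](=O)[O-])C(C)=C(C#CC(C)(O[Si](C)(C)C(C)(C)C)C=C)C1(C)C | intermediate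
20 | {(1S,5R)-5-[2-(TBSO)ethyl]-3-[3-(TBSO)-3-methylpent-4-en-1-yn-1-yl]-2,4,4-trimethylcyclohex-2-en-1-yl}diazene | CC(C)(C)[Si](C)(C)OCC[C@H]1C[C@H](N=N)C(C)=C(C#CC(C)(O[Si](C)(C)C(C)(C)C)C=C)C1(C)C | intermediate
21 | tert-butyl(2-{(1R,5R)-5-[3-(TBSO)-3-methylpent-4-en-1-yn-1-yl]-4,6,6-trimethylcyclohex-3-en-1-yl}ethoxy)dimethylsilane | CC(C)(C)[Si](C)(C)OCC[C@H]1CC=C(C)[C@@H](C#CC(C)(O[Si](C)(C)C(C)(C)C)C=C)C1(C)C | intermediate
22 | 2-[(1R,5R)-5-(3-hydroxy-3-methylpent-4-en-1-yn-1-yl)-4,6,6-trimethylcyclohex-3-en-1-yl]ethan-1-ol | OCC[C@H]1CC=C(C)[C@@H](C#CC(C)(O)C=C)C1(C)C | intermediate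
23 | 2-[(1R,5R)-5-(3-hydroxy-3-methylpent-4-en-1-yn-1-yl)-4,6,6-trimethylcyclohex-3-en-1-yl]acetaldehyde | O=CC[C@H]1CC=C(C)[C@@H](C#CC(C)(O)C=C)C1(C)C | intermediate
24 | 3-methyl-5-[(1R,5S)-2,6,6-trimethyl-5-(3-methylbut-2-en-1-yl)cyclohex-2-en-1-yl]pent-1-en-4-yn-3-ol | CC(C)=CC[C@H]1CC=C(C)[C@@H](C#CC(C)(O)C=C)C1(C)C | intermediate
25 | (1E)-3-methyl-1-[(1R,5S)-2,6,6-trimethyl-5-(3-methylbut-2-en-1-yl)cyclohex-2-en-1-yl]penta-1,4-dien-3-ol | CC(C)=CC[C@H]1CC=C(C)[C@@H](/C=C/C(C)(O)C=C)C1(C)C | intermediate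
26 | {(2E,4E)-3-methyl-5-[(1R,5S)-2,6,6-trimethyl-5-(3-methylbut-2-en-1-yl)cyclohex-2-en-1-yl]penta-2,4-dien-1-yl}triphenylphosphonium bromide | CC(C)=CC[C@H]1CC=C(C)[C@@H](/C=C/C(C)=C/C[P+](c2ccccc2)(c2ccccc2)c2ccccc2)C1(C)C.[Br-] | intermediate
27 | (2E,4E,6E)-2,7-dimethylocta-2,4,6-trienedial | O=C/C(C)=C/C=C/C=C(C)/C=O | starting material
28 | (2E,4E,6E,8E,10E,12E)-2,7,11-trimethyl-13-[(1R,5S)-2,6,6-trimethyl-5-(3-methylbut-2-en-1-yl)cyclohex-2-en-1-yl]trideca-2,4,6,8,10,12-hexaenal | CC(C)=CC[C@H]1CC=C(C)[C@@H](/C=C/C(C)=C/C=C/C(C)=C/C=C/C=C(C)/C=O)C1(C)C | intermediate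
29 | (1S,5S)-5-[2-(TBSO)ethyl]-3-[3-(TBSO)-3-methylpent-4-en-1-yn-1-yl]-2,4,4-trimethylcyclohex-2-en-1-ol | CC(C)(C)[Si](C)(C)OCC[C@H]1C[C@H](O)C(C)=C(C#CC(C)(O[Si](C)(C)C(C)(C)C)C=C)C1(C)C | intermediate
30 | N-{(1R,5R)-5-[2-(TBSO)ethyl]-3-[3-(TBSO)-3-methylpent-4-en-1-yn-1-yl]-2,4,4-trimethylcyclohex-2-en-1-yl}-2-nitrobenzenesulfonohydrazide | CC(C)(C)[Si](C)(C)OCC[C@H]1C[C@@H](N(N)S(=O)(=O)c2ccccc2[N+](=O)[O-])C(C)=C(C#CC(C)(O[Si](C)(C)C(C)(C)C)C=C)C1(C)C | intermediate
31 | {(1R,5R)-5-[2-(TBSO)ethyl]-3-[3-(TBSO)-3-methylpent-4-en-1-yn-1-yl]-2,4,4-trimethylcyclohex-2-en-1-yl}diazene | CC(C)(C)[Si](C)(C)OCC[C@H]1C[C@@H](N=N)C(C)=C(C#CC(C)(O[Si](C)(C)C(C)(C)C)C=C)C1(C)C | intermediate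
32 | tert-butyl(2-{(1R,5S)-5-[3-(TBSO)-3-methylpent-4-en-1-yn-1-yl]-4,6,6-trimethylcyclohex-3-en-1-yl}ethoxy)dimethylsilane | CC(C)(C)[Si](C)(C)OCC[C@H]1CC=C(C)[C@H](C#CC(C)(O[Si](C)(C)C(C)(C)C)C=C)C1(C)C | intermediate
33 | 2-[(1R,5S)-5-(3-hydroxy-3-methylpent-4-en-1-yn-1-yl)-4,6,6-trimethylcyclohex-3-en-1-yl]ethan-1-ol | OCC[C@H]1CC=C(C)[C@H](C#CC(C)(O)C=C)C1(C)C | intermediate
34 | 2-[(1R,5S)-5-(3-hydroxy-3-methylpent-4-en-1-yn-1-yl)-4,6,6-trimethylcyclohex-3-en-1-yl]acetaldehyde | O=CC[C@H]1CC=C(C)[C@H](C#CC(C)(O)C=C)C1(C)C | intermediate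
35 | ethyl (2E)-4-[(1R,5S)-5-(3-hydroxy-3-methylpent-4-en-1-yn-1-yl)-4,6,6-trimethylcyclohex-3-en-1-yl]-2-methylbut-2-enoate | CCOC(=O)/C(C)=C/C[C@H]1CC=C(C)[C@H](C#CC(C)(O)C=C)C1(C)C | intermediate
36 | (2E)-4-{(1R,5S)-5-[(1E)-3-hydroxy-3-methylpenta-1,4-dien-1-yl]-4,6,6-trimethylcyclohex-3-en-1-yl}-2-methylbut-2-en-1-ol | OC/C(C)=C/C[C@H]1CC=C(C)[C@H](/C=C/C(C)(O)C=C)C1(C)C | intermediate
37 | (2E)-4-{(1R,5S)-5-[(1E)-3-hydroxy-3-methylpenta-1,4-dien-1-yl]-4,6,6-trimethylcyclohex-3-en-1-yl}-2-methylbut-2-en-1-yl acetate | CC(=O)OC/C(C)=C/C[C@H]1CC=C(C)[C@H](/C=C/C(C)(O)C=C)C1(C)C | intermediate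
38 | {(2E,4E)-5-[(1S,5R)-5-[(2E)-4-acetoxy-3-methylbut-2-en-1-yl]-2,6,6-trimethylcyclohex-2-en-1-yl]-3-methylpenta-2,4-dien-1-yl}triphenylphosphonium bromide | CC(=O)OC/C(C)=C/C[C@H]1CC=C(C)[C@H](/C=C/C(C)=C/C[P+](c2ccccc2)(c2ccccc2)c2ccccc2)C1(C)C.[Br-] | intermediate
39 | O-acetate of the target (acetylated at the side-chain hydroxyl of ring B) | CC(C)=CC[C@H]1CC=C(C)[C@@H](/C=C/C(C)=C/C=C/C(C)=C/C=C/C=C(C)/C=C/C=C(C)/C=C/[C@H]2C(C)=CC[C@H](C/C=C(\C)COC(C)=O)C2(C)C)C1(C)C | intermediate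
40 | (all-E)-(2S,6R,2′R,6′S)-2-(3-methylbut-2-en-1-yl)-2′-[(2E)-4-hydroxy-3-methylbut-2-en-1-yl]-ε,ε-carotene | CC(C)=CC[C@H]1CC=C(C)[C@@H](/C=C/C(C)=C/C=C/C(C)=C/C=C/C=C(C)/C=C/C=C(C)/C=C/[C@H]2C(C)=CC[C@H](C/C=C(\C)CO)C2(C)C)C1(C)C | target

**Step count and risks**

Total step count: 25.
Longest linear sequence: 16 steps (steps 1–5, 7, 8, 17–24, 25; the ring A arm through steps 9–16 and 25 is equally long).

Steps most likely to fail:

1. Step 1. The small sp2 Grignard reagent may be transferred with poor enantioface discrimination, or C-methylation of the magnesium enolate may be slow enough for proton exchange to erode regiocontrol. Fallback, setting out from 1 and returning at 5: the same vinylation–methylation with CuI and no chiral ligand should give racemic 2,2-dimethyl-3-vinylcyclohexan-1-one F1. Addition of lithiated (S)-N,S-dimethyl-S-phenylsulfoximine (n-BuLi, THF, −78 °C) to F1 should give diastereomeric β-hydroxysulfoximines that are separated by chromatography. The adduct of the (R)-ketone, (S)-N-methyl-S-{[(3R)-1-hydroxy-2,2-dimethyl-3-vinylcyclohexyl]methyl}-S-phenylsulfoximine F2, is then heated in toluene at 110 °C, where retro-addition releases the sulfoximine and returns resolved 5.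

2. Step 8. The chromate ester of the hindered tertiary carbinol may ionise and dehydrate to a cross-conjugated trienyne faster than it undergoes the [3,3] shift. Fallback, setting out from 10 and returning at 17: deprotonation of the only α-hydrogen with KN(SiMe3)2 and trapping with N-phenylbis(trifluoromethanesulfonimide) should give the enol triflate (5R)-5-[2-(TBSO)ethyl]-2,6,6-trimethylcyclohex-1-en-1-yl trifluoromethanesulfonate F3. Sonogashira coupling of F3 with 14 (Pd(PPh3)4, CuI, Et3N, DMF) should give the ring dienyne tert-butyl(2-{(1R)-3-[3-(TBSO)-3-methylpent-4-en-1-yn-1-yl]-2,2,4-trimethylcyclohex-3-en-1-yl}ethoxy)dimethylsilane F4. Allylic oxidation of the ring methylene next to the tetrasubstituted alkene (CrO3·3,5-dimethylpyrazole, CH2Cl2, −20 °C) then returns 17.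

3. Step 10 (the same risk attaches to step 18). Mitsunobu displacement at the ring carbinol may be outrun by elimination to a diene or by SN2′ attack, or the diazene may decompose by a radical path that scrambles C6. Fallback, setting out from 18 and returning at 21: formylation (formic acetic anhydride, pyridine) gives the allylic formate (1R,5S)-5-[2-(TBSO)ethyl]-3-[3-(TBSO)-3-methylpent-4-en-1-yn-1-yl]-2,4,4-trimethylcyclohex-2-en-1-yl formate F5. Palladium-catalysed decarboxylative hydrogenolysis (Pd(OAc)2, PBu3, THF, 23 → 50 °C) follows: zerovalent palladium ionises the formate with inversion, loss of CO2 gives a palladium hydride, and hydrogen is delivered from the metal face to the more substituted allyl terminus. This places H at C6 anti to the original C–O bond, the same outcome as the diazene route, and gives 21.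

Further compounds
F1 | step 1 | racemic 2,2-dimethyl-3-vinylcyclohexan-1-one | C=CC1CCCC(=O)C1(C)C
F2 | step 1 | (S)-N-methyl-S-{[(3R)-1-hydroxy-2,2-dimethyl-3-vinylcyclohexyl]methyl}-S-phenylsulfoximine (carbinol centre unassigned) | C=C[C@H]1CCCC(O)(C[S@@](=O)(=NC)c2ccccc2)C1(C)C
F3 | step 8 | (5R)-5-[2-(TBSO)ethyl]-2,6,6-trimethylcyclohex-1-en-1-yl trifluoromethanesulfonate | CC(C)(C)[Si](C)(C)OCC[C@H]1CCC(C)=C(OS(=O)(=O)C(F)(F)F)C1(C)C
F4 | step 8 | tert-butyl(2-{(1R)-3-[3-(TBSO)-3-methylpent-4-en-1-yn-1-yl]-2,2,4-trimethylcyclohex-3-en-1-yl}ethoxy)dimethylsilane | CC(C)(C)[Si](C)(C)OCC[C@H]1CCC(C)=C(C#CC(C)(O[Si](C)(C)C(C)(C)C)C=C)C1(C)C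
F5 | step 10 | (1R,5S)-5-[2-(TBSO)ethyl]-3-[3-(TBSO)-3-methylpent-4-en-1-yn-1-yl]-2,4,4-trimethylcyclohex-2-en-1-yl formate | CC(C)(C)[Si](C)(C)OCC[C@H]1C[C@@H](OC=O)C(C)=C(C#CC(C)(O[Si](C)(C)C(C)(C)C)C=C)C1(C)C
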